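**Plan**

- Retrosynthesis: the C7 acetate is made last by inverting esterification of the 7β-alcohol. Ring B is then cut at C7–C8, the bond between the carbinol carbon C7 and C8, the ring-B carbon that carries the exocyclic C17 methylene.
- This 2-methylenecyclohexanol unit of ring B (C7–O next to C8=C17) is the retron of a nickel-catalysed reductive aldehyde/terminal-alkyne cyclization. The precursor is the 7,8-seco ynal, with the C7 aldehyde on C6 and the ethynyl group C8≡C17 on C9.
- Alkyne and aldehyde both come from ozonolysis of the C7=C8 olefin of a labd-7-ene (the C8 methyl ketone becomes the alkyne). The olefin comes from dehydration of the 8α-ol of sclareol. C13–C14 is cut by Horner–Wadsworth–Emmons logic back to the C13 methyl ketone obtained by excising the vinyl group of sclareol.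
- Forward order: side chain (steps 1–3), ring B opened (steps 4–5), alkyne installed (steps 6–8), ring B re-closed with the oxygen now on C7 and the former C8 methyl as the exocyclic methylene (step 9), desilylation and inversion to the acetate (steps 10–11).
- Stereochemistry: C5, C9 and C10 are those of (−)-sclareol and no bond to them is broken. C13 comes from a ligand-controlled copper hydride conjugate reduction. C7 is set equatorial (7β) by the planar nickelacycle of the key step and inverted to the axial 7α-acetate by the Mitsunobu reaction.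

Key step: step 9

Assumption: in step 3 the (R)-bisphosphine is taken to deliver hydride to the C13 face of the (E)-enoate that gives 13S; if a model reduction shows the opposite sense, the (S)-ligand is used with no other change.

**Route**

Step 1
Reactants: 1 (−)-sclareol
Product: 3 8α-hydroxy-14,15-dinorlabdan-13-one, via labdane-8α,13,14,15-tetraol 2 (not isolated)
Conditions: OsO4 (2 mol %), NaIO4 (4 equiv), 2,6-lutidine, dioxane/H2O 3:1, 20 °C
Reagents that add atoms: none
Why: Lemieux–Johnson oxidation, in which OsO4 dihydroxylates the only olefin and periodate cleaves both glycol C–C bonds of the resulting 13,14,15-triol, so that C13 emerges as the methyl ketone while the decalin stereocentres are untouched.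

Step 2
Reactants: 3 8α-hydroxy-14,15-dinorlabdan-13-one
Product: 4 methyl (13E)-8α-hydroxylabd-13-en-15-oate
Conditions: (MeO)2P(O)CH2CO2Me (1.5 equiv), NaH (1.4 equiv), THF, 0 °C then 60 °C; E isomer separated from the minor Z isomer on silica
Reagents that add atoms: trimethyl phosphonoacetate COC(=O)CP(=O)(OC)OC
Why: Horner–Wadsworth–Emmons olefination of the methyl ketone should favour the E enoate (ester trans to the larger C12 chain), and the stabilised phosphonate anion is too weak a base to deprotonate the tertiary 8-OH, which keeps oxa-Michael closure to the 8,13-ether from competing.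

Step 3
Reactants: 4 methyl (13E)-8α-hydroxylabd-13-en-15-oate
Product: 5 methyl (13S)-8α-hydroxylabdan-15-oate
Conditions: Cu(OAc)2·H2O (3 mol %), (R)-DTBM-SEGPHOS (3 mol %), (EtO)2MeSiH (2 equiv), t-BuOH (2 equiv), toluene, 20 °C; NH4F/MeOH work-up
Reagents that add atoms: none
Why: asymmetric copper hydride 1,4-reduction of a geometrically pure β,β-disubstituted enoate, in which the chiral bisphosphine alone decides the face of hydride delivery at C13 (the decalin stereocentres are too remote to interfere) and the tertiary alcohol is left alone.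

Step 4
Reactants: 5 methyl (13S)-8α-hydroxylabdan-15-oate
Product: 6 methyl (13S)-labd-7-en-15-oate
Conditions: conc. H2SO4 (2 equiv), MeOH, 0 to 20 °C, stopped at full conversion of 5
Reagents that add atoms: none
Why: acid-promoted E1 dehydration in which the C8 cation should lose the axial 7α-hydrogen under kinetic control, the same proton loss that ends cationic cyclizations of this skeleton, to give the trisubstituted 7-ene, while the saturated ester chain cannot trap the cation.

Step 5
Reactants: 6 methyl (13S)-labd-7-en-15-oate
Product: 8 methyl (13S)-7,7-dimethoxy-8-oxo-7,8-secolabdan-15-oate, via keto aldehyde 7 (not isolated)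
Conditions: O3, CH2Cl2/MeOH 4:1, −78 °C; Me2S, −78 to 20 °C; then HC(OMe)3 (3 equiv), PPTS (5 mol %), MeOH, 20 °C
Reagents that add atoms: ozone [O-][O+]=O; trimethyl orthoformate COC(OC)OC
Why: ozonolysis with reductive work-up cuts C7=C8 into the C7 aldehyde and the C8 methyl ketone, and only the unhindered aldehyde is acetalised because the ketone is α-branched and flanked by the quaternary C10, the mild acid being chosen to avoid enolisation towards C9.

Step 6
Reactants: 8 methyl (13S)-7,7-dimethoxy-8-oxo-7,8-secolabdan-15-oate
Product: 9 methyl (13S)-8-(diethoxyphosphoryloxy)-7,7-dimethoxy-7,8-secolabd-8(17)-en-15-oate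
Conditions: LiN(iPr)2 (1.05 equiv), THF, −78 °C; ClP(O)(OEt)2 (1.1 equiv), −78 to 0 °C
Reagents that add atoms: diethyl chlorophosphate CCOP(=O)(Cl)OCC
Why: kinetic deprotonation of the ketone occurs at the unhindered C17 methyl and not at the neopentyl-type C9–H (nor at the less acidic ester), and O-phosphorylation of this enolate gives the 1-alken-2-yl phosphate, the first half of the standard methyl ketone to terminal alkyne conversion.

Step 7
Reactants: 9 methyl (13S)-8-(diethoxyphosphoryloxy)-7,7-dimethoxy-7,8-secolabd-8(17)-en-15-oate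
Product: 10 methyl (13S)-7,7-dimethoxy-7,8-secolabd-8(17)-yn-15-oate
Conditions: LiN(iPr)2 (3.5 equiv), THF, −78 °C, 1 h; aqueous NH4Cl quench at −78 °C
Reagents that add atoms: none
Why: base-induced β-elimination of diethyl phosphate from the enol phosphate gives the lithium acetylide, protonated on quench, while the ester enolate formed by the excess base at −78 °C is returned unchanged and neither C9 nor C13 is deprotonated.

Step 8
Reactants: 10 methyl (13S)-7,7-dimethoxy-7,8-secolabd-8(17)-yn-15-oate
Product: 11 methyl (13S)-7-oxo-7,8-secolabd-8(17)-yn-15-oate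
Conditions: PPTS (0.2 equiv), acetone/H2O 10:1, 50 °C
Reagents that add atoms: water O
Why: mild acid-catalysed acetal hydrolysis frees the aldehyde without touching the methyl ester or the terminal alkyne.

Step 9
Reactants: 11 methyl (13S)-7-oxo-7,8-secolabd-8(17)-yn-15-oate
Product: 12 methyl (13S)-7β-(triethylsilyloxy)labd-8(17)-en-15-oate
Conditions: Ni(cod)2 [bis(1,5-cyclooctadiene)nickel] (10 mol %), IMes·HCl (1,3-dimesitylimidazolium chloride, 10 mol %), KOtBu (10 mol %), Et3SiH (3 equiv), THF, 20 °C, slow addition of 11
Reagents that add atoms: triethylsilane CC[SiH](CC)CC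
Why: Zerovalent nickel carrying the N-heterocyclic carbene binds the aldehyde and the alkyne and undergoes oxidative cyclization to a five-membered nickel alkoxide–vinyl metallacycle, which forms the C7–C8 bond; σ-bond metathesis with Et3SiH silylates the oxygen and C–H reductive elimination at C17 releases the exocyclic methylene and the catalyst. The closest known reaction type is the nickel-catalysed reductive cyclization of ynals with silanes to 2-alkylidenecycloalkanol silyl ethers, which is established for terminal alkynes and six-membered rings. Ring B closes in the 6-exo-dig mode, the only one in which nickel can span O and C17, since the 7-endo alternative would place an E olefin in a seven-membered ring. The new stereocentre C7 is controlled by a chair-like transition state anchored on ring A, whose C6 and C9 arms are trans-diequatorial (C5 and C10 fixed): the planar metallacycle needs O–C7–C8=C17 syn-coplanar, which puts the C7–O bond equatorial (7β) and the C7–H axial. The step needs C–C bond formation to outrun alkyne oligomerisation and simple hydrosilylation, which is secured by intramolecularity, slow addition and the Thorpe–Ingold effect of the quaternary C10; the methyl ester is inert and C9 and C13 cannot epimerise under these neutral conditions.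

Step 10
Reactants: 12 methyl (13S)-7β-(triethylsilyloxy)labd-8(17)-en-15-oate
Product: 13 methyl (13S)-7β-hydroxylabd-8(17)-en-15-oate
Conditions: PPTS (0.2 equiv), MeOH, 20 °C
Reagents that add atoms: none
Why: acid-catalysed methanolysis removes the triethylsilyl ether at room temperature, conditions under which the allylic alcohol does not ionise and the methyl ester is unchanged.

Step 11
Reactants: 13 methyl (13S)-7β-hydroxylabd-8(17)-en-15-oate
Product: 14 methyl (13S)-7α-acetoxylabd-8(17)-en-15-oate (5S,7R,9R,10S,13S; the target)
Conditions: PPh3 (2 equiv), DIAD (2 equiv), AcOH (3 equiv), THF, 0 to 20 °C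
Reagents that add atoms: acetic acid CC(=O)O
Why: Mitsunobu esterification displaces the equatorial oxyphosphonium group by acetate with inversion to give the axial 7α-acetate, and because the equatorial C7–O bond lies in the nodal plane of the C8=C17 π bond, ionisation and SN2′ attack at C17 should not compete.

**Compound list**

1 | (−)-sclareol, (13R)-labd-14-ene-8α,13-diol | C[C@@]1(O)CC[C@H]2C(C)(C)CCC[C@]2(C)[C@H]1CC[C@@](C)(O)C=C | starting material
2 | (13R)-labdane-8α,13,14,15-tetraol, mixture at C14 | C[C@@]1(O)CC[C@H]2C(C)(C)CCC[C@]2(C)[C@H]1CC[C@@](C)(O)C(O)CO | intermediate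
3 | 8α-hydroxy-14,15-dinorlabdan-13-one | C[C@@]1(O)CC[C@H]2C(C)(C)CCC[C@]2(C)[C@H]1CCC(C)=O | intermediate
4 | methyl (13E)-8α-hydroxylabd-13-en-15-oate | C[C@@]1(O)CC[C@H]2C(C)(C)CCC[C@]2(C)[C@H]1CC/C(C)=C/C(=O)OC | intermediate
5 | methyl (13S)-8α-hydroxylabdan-15-oate | C[C@@]1(O)CC[C@H]2C(C)(C)CCC[C@]2(C)[C@H]1CC[C@H](C)CC(=O)OC | intermediate
6 | methyl (13S)-labd-7-en-15-oate | CC1=CC[C@H]2C(C)(C)CCC[C@]2(C)[C@H]1CC[C@H](C)CC(=O)OC | intermediate
7 | methyl (13S)-7,8-dioxo-7,8-secolabdan-15-oate (ring A with the CH2CHO arm on C5 and, on C10, the C9 carbon bearing the acetyl group and the side chain) | O=CC[C@H]1C(C)(C)CCC[C@]1(C)[C@H](C(C)=O)CC[C@H](C)CC(=O)OC | intermediate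
8 | methyl (13S)-7,7-dimethoxy-8-oxo-7,8-secolabdan-15-oate | COC(OC)C[C@H]1C(C)(C)CCC[C@]1(C)[C@H](C(C)=O)CC[C@H](C)CC(=O)OC | intermediate
9 | methyl (13S)-8-(diethoxyphosphoryloxy)-7,7-dimethoxy-7,8-secolabd-8(17)-en-15-oate | COC(OC)C[C@H]1C(C)(C)CCC[C@]1(C)[C@H](C(=C)OP(=O)(OCC)OCC)CC[C@H](C)CC(=O)OC | intermediate
10 | methyl (13S)-7,7-dimethoxy-7,8-secolabd-8(17)-yn-15-oate | COC(OC)C[C@H]1C(C)(C)CCC[C@]1(C)[C@H](C#C)CC[C@H](C)CC(=O)OC | intermediate
11 | methyl (13S)-7-oxo-7,8-secolabd-8(17)-yn-15-oate (the ynal: C7 aldehyde, ethynyl C8≡C17 on C9) | O=CC[C@H]1C(C)(C)CCC[C@]1(C)[C@H](C#C)CC[C@H](C)CC(=O)OC | intermediate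
12 | methyl (13S)-7β-(triethylsilyloxy)labd-8(17)-en-15-oate | C=C1[C@@H](O[Si](CC)(CC)CC)C[C@H]2C(C)(C)CCC[C@]2(C)[C@H]1CC[C@H](C)CC(=O)OC | intermediate
13 | methyl (13S)-7β-hydroxylabd-8(17)-en-15-oate | C=C1[C@@H](O)C[C@H]2C(C)(C)CCC[C@]2(C)[C@H]1CC[C@H](C)CC(=O)OC | intermediate
14 | methyl (13S)-7α-acetoxylabd-8(17)-en-15-oate (5S,7R,9R,10S,13S) | C=C1[C@H](OC(C)=O)C[C@H]2C(C)(C)CCC[C@]2(C)[C@H]1CC[C@H](C)CC(=O)OC | target

**Step count and risks**

Total steps: 11. Longest linear sequence: 11 (the route is linear from sclareol).

Steps most likely to fail: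

Step 9. The oxidative cyclization may be slow at the hindered propargylic alkyne, so that alkyne oligomerisation or plain hydrosilylation takes over, or the C7 selectivity may erode. Fallback, setting out from ketone 8 and dispensing with the alkyne: KN(SiMe3)2 and PhNTf2 in THF at −78 °C should give the kinetic 1-alken-2-yl triflate, methyl (13S)-7,7-dimethoxy-8-(trifluoromethanesulfonyloxy)-7,8-secolabd-8(17)-en-15-oate F1. PPTS in wet acetone then frees the aldehyde, methyl (13S)-7-oxo-8-(trifluoromethanesulfonyloxy)-7,8-secolabd-8(17)-en-15-oate F2. An intramolecular Nozaki–Hiyama–Kishi reaction (CrCl2 in excess, NiCl2 1 mol %, DMF, 20 °C) closes the same C7–C8 bond, with the chromium alkoxide expected in the equatorial position of the chair-like closure, and the route is rejoined at 13.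

Step 4. Proton loss from the C8 cation may be poorly regioselective, giving the 8(17)- and 8(9)-olefins beside the 7-ene, and prolonged acid exposure drifts towards the tetrasubstituted olefin. Regioisomers that survive would be removed after step 5, where only the 7-ene gives the keto acetal. Fallback, setting out from 5 and fixing the olefin position through a ketone: SOCl2 in pyridine at −78 °C (anti elimination from the equatorial chlorosulfite, only methyl hydrogens antiperiplanar) should give methyl (13S)-labd-8(17)-en-15-oate F3. Ozonolysis (O3, CH2Cl2/MeOH, −78 °C; Me2S) gives methyl (13S)-8-oxo-17-norlabdan-15-oate F4. LiN(iPr)2 and PhNTf2 at −78 °C deprotonate the unhindered C7 methylene to give methyl (13S)-8-(trifluoromethanesulfonyloxy)-17-norlabd-7-en-15-oate F5. Negishi methylation (MeZnCl, Pd(PPh3)4, THF, 50 °C) returns to 6 with the double bond fixed at C7=C8.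

Step 11. Backside attack on the equatorial oxyphosphonium ion passes the axial hydrogens on C5 and C9 and may be slow, leaving room for elimination to the diene or for recovered alcohol. Fallback, setting out from 13 and inverting C7 by redox: Dess–Martin periodinane in CH2Cl2 gives the enone, methyl (13S)-7-oxolabd-8(17)-en-15-oate F6. Corey–Bakshi–Shibata reduction with (S)-2-methyl-CBS-oxazaborolidine and BH3·SMe2 in THF at −20 °C is 1,2-selective and reagent-controlled; with the vinylic C8 as the large group, hydride should arrive on the β face to give methyl (13S)-7α-hydroxylabd-8(17)-en-15-oate F7. Acetylation (Ac2O, pyridine, DMAP) then gives 14.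

**Further compounds**

F1 | step 9 | methyl (13S)-7,7-dimethoxy-8-(trifluoromethanesulfonyloxy)-7,8-secolabd-8(17)-en-15-oate | COC(OC)C[C@H]1C(C)(C)CCC[C@]1(C)[C@H](C(=C)OS(=O)(=O)C(F)(F)F)CC[C@H](C)CC(=O)OC
F2 | step 9 | methyl (13S)-7-oxo-8-(trifluoromethanesulfonyloxy)-7,8-secolabd-8(17)-en-15-oate | O=CC[C@H]1C(C)(C)CCC[C@]1(C)[C@H](C(=C)OS(=O)(=O)C(F)(F)F)CC[C@H](C)CC(=O)OC
F3 | step 4 | methyl (13S)-labd-8(17)-en-15-oate | C=C1CC[C@H]2C(C)(C)CCC[C@]2(C)[C@H]1CC[C@H](C)CC(=O)OC
F4 | step 4 | methyl (13S)-8-oxo-17-norlabdan-15-oate | O=C1CC[C@H]2C(C)(C)CCC[C@]2(C)[C@H]1CC[C@H](C)CC(=O)OC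
F5 | step 4 | methyl (13S)-8-(trifluoromethanesulfonyloxy)-17-norlabd-7-en-15-oate | FC(F)(F)S(=O)(=O)OC1=CC[C@H]2C(C)(C)CCC[C@]2(C)[C@H]1CC[C@H](C)CC(=O)OC
F6 | step 11 | methyl (13S)-7-oxolabd-8(17)-en-15-oate | C=C1C(=O)C[C@H]2C(C)(C)CCC[C@]2(C)[C@H]1CC[C@H](C)CC(=O)OC
F7 | step 11 | methyl (13S)-7α-hydroxylabd-8(17)-en-15-oate | C=C1[C@H](O)C[C@H]2C(C)(C)CCC[C@]2(C)[C@H]1CC[C@H](C)CC(=O)OC
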